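Remark on the chemistry (assumption): 1,11-dibromoundecane (2), N-methoxy-N-methylacetamide (6), the chiral phosphine and the oxazaborolidine are taken as commercial. Ring atoms are numbered C1 (secondary carbinol), C2=C3, C4, C5 (tertiary carbinol), C6; chain atoms are C1' to C16'.

## Analysis of the target

Compound 18 is a cyclohexene with a secondary allylic carbinol at C1, the C2=C3 double bond, methylenes at C4 and C6, and a tertiary carbinol at C5. C5 also carries an unbranched sixteen-carbon chain: eleven methylenes, a Z double bond at C12'=C13', three more methylenes and a terminal phenyl ring. There are two stereocentres, C1 (S) and C5 (S), with both hydroxyl groups on the same ring face (cis-1,3-diol), plus the Z geometry in the chain. The Z-alkene must be kept away from isomerising metals, hydrogenation and electrophilic halogen. In any ring-ketone precursor the C5 oxygen is β to the carbonyl, so base can expel it and the ring then aromatises to a 3-alkylphenol. The main difficulty is C5: its three carbon neighbours C4, C6 and C1' are all methylenes, so its configuration cannot come from ordinary size discrimination at a ketone. The second difficulty is the cis relation of C1 to C5 across C6, for which the ring gives no strong bias because either C5 substituent can be pseudo-axial. The strategy rests on the position of C5: it lies opposite C2 and is flanked by C4 and C6, just as C3 of a 3,3-disubstituted cyclobutanone is flanked by its two α-methylenes. Such a cyclobutanone has a mirror plane, so inserting the C2–C3 unit between the carbonyl carbon and one of the two α-methylenes builds the ring and fixes C5 in the same event.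

## Retrosynthetic reasoning

18 ⇒ 17. The last bond cut is the O–Si bond of a tertiary silyl ether at C5. The C5 oxygen stays masked through every ketone stage, which blocks retro-aldol and dehydration pathways. The forward step needs only a fluoride source, at a stage where no carbonyl is left in the ring.

17 ⇒ 16. The C1–H bond is cut, leading back to the enone. The C1 oxygen is then simply the carbonyl oxygen delivered by the ring-forming step. The forward reduction must add hydride to the face anti to the C5 oxygen. This is assigned to a chiral catalyst rather than to the substrate, because the two C5 substituents give no dependable facial bias. A further gain is that any minor enantiomer of 16 becomes a trans diastereomer of 17, which can be separated.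

16 ⇒ 14 + 15. The bonds C1–C2 and C3–C4 are cut. C2 and C3 are the only ring atoms bearing neither a heteroatom nor the quaternary centre, so removing them as ethyne 15 leaves a four-membered ketone 14 that already holds the chain, the protected oxygen and the carbonyl. This is preferred over cuts next to C5, which would require building the CH2-flanked carbinol stereoselectively by addition to a ketone. The forward step gains one ring, two C–C bonds and the C5 stereocentre. It must choose one of two enantiotopic ring bonds of 14, outrun oligomerisation of 15, and keep the silyloxy group.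

14 ⇒ 13 ⇒ 10 + 12. The four-membered ring is divided into the C=C bond of enol ether 10 and ketene 12, generated in the flask from 11. The polarity match joins the nucleophilic terminal carbon of 10 to the central ketene carbon, which places the oxygen-bearing carbon 1,3 to the carbonyl, as needed for C5. The two chlorines that make the ketene reactive are then removed reductively, which restores the mirror plane.

10 ⇒ 8 (through 9). The O–Si bond of the enol ether is cut. The forward step has to deprotonate the methyl group of 8, not the methylene, so that the ring oxygen ends up on the chain-bearing carbon.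

8 ⇒ 7 + 6, and 7 ⇒ 5. The bond between the carbonyl carbon and C1' is cut. The sixteen-carbon chain arrives as organomagnesium 7 and the two future ring carbons as the N-methoxy amide 6, which stops cleanly at the ketone stage.

5 ⇒ 4 ⇒ 1 + 2 (through 3). The Z-alkene comes from syn semi-hydrogenation of an alkyne, and the alkyne from alkylation of acetylide 3 with an excess of dibromide 2. The alkyne is reduced early, because an internal alkyne would compete with 15 in the nickel step.

## Alternatives that were turned down

Alternative 1: The ring would be disconnected at C4–C5 by a sigmatropic shift, with C1' present as a carboxyl carbon. In the forward key step the silyl ketene acetal of vinyl lactone A1 rearranges through the boat transition state enforced by the lactone ring. This forms C4–C5 and the C2=C3 double bond and gives acid A2. In its favour, the shift is stereospecific, C1 is already present in A1, and the cis relation of the two oxygens follows from the geometry of A1 rather than from a reduction. On these two points (certainty of the key step, relative configuration) it is stronger than the chosen route. Against it, A1 needs three functionalised ring centres from the chiral pool, probably seven or more steps. Moreover A2 has only C1' of the chain: the remaining fifteen carbons with the Z-alkene must be joined at a neopentyl-type carbon next to the fully substituted C5, which needs reduction, activation and a sluggish sp3–sp3 coupling, or a spiro-epoxide detour. The total would be well above fifteen linear steps. The chosen route offers instead a chain that is complete before the ring is formed and a single catalytic step for ring and stereocentre.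

Alternative 2: C5 would come from a titanium–tartrate asymmetric epoxidation, and C1–C6 from an acyl-anion opening. In the forward key step a lithiated methyl-dithiane opens epoxy tosylate A3 at the oxirane methylene, and the C5 alkoxide so released displaces the tosylate to give the new oxirane A4 on the C4 arm. In its favour, every step has close precedent and the absolute configuration of C5 is predictable from the epoxidation rule. On predictability it is stronger than the chosen route. Against it, A4 is still far from the ring: C3 must be added by a one-carbon opening and the dithiane removed with thiophilic or oxidising reagents beside the Z-alkene. The ring must then be closed by a base-mediated aldol condensation on a β-oxygenated ketone, exactly the conditions under which the C5 oxygen can be expelled and the ring aromatise. The sequence is linear, at least twelve steps, and arrives only at the stage of 16, so the C1 reduction problem remains. The chosen route replaces about seven of these steps by one and never exposes the β-oxygenated ketone to base.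

Alternative 3: The C1–O bond would be made from the C5 oxygen across the ring, on a cyclohexene obtained by Birch reduction of an aryl ether and addition of the chain as an organometallic. In the forward key step an electrophilic iodine source activates the ring alkene of carbonate A5. The carbonyl oxygen adds to C1 anti to iodine with loss of the tert-butyl group, giving bridged iodocarbonate A6. Elimination of HI, which can only go towards C3 because C1 is a bridgehead, and carbonate hydrolysis would finish the ring. In its favour, the cis-1,3 relation is enforced by the tether, which is stronger than any ketone reduction, including step 8 of the chosen route, and all reactions are known. Against it, the tertiary carbinol of A5 is formed by addition to a ketone whose two arms differ only beyond the α-methylenes, so there is no good source of absolute configuration and a resolution of a tertiary alcohol would be needed. Electrophilic iodine is also incompatible with the chain Z-alkene, so the chain must be carried as an alkyne and semi-hydrogenated last, next to the ring alkene. Step count is similar to the chosen route. The chosen route offers catalyst control of the absolute configuration at C5 and carries the Z-alkene from the second step.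

Key step: step 7

## Route

Step 1
Reactants: 1 5-phenylpent-1-yne; 2 1,11-dibromoundecane
Product: 4 16-bromo-1-phenylhexadec-4-yne, via lithium 5-phenylpent-1-yn-1-ide 3 (not isolated)
Conditions: n-BuLi, THF, −78 °C; then 2 (3 equiv), DMPU, −78 °C to rt
Reagents that add atoms: none
Why: Alkylation of a lithium acetylide with a primary bromide (SN2) in THF/DMPU; the excess of 2 should keep double alkylation low, and unreacted 2 is recovered.

Step 2
Reactants: 4 16-bromo-1-phenylhexadec-4-yne
Product: 5 (Z)-16-bromo-1-phenylhexadec-4-ene
Conditions: H2 (1 atm), Pd/CaCO3 poisoned with Pb(OAc)2 (Lindlar catalyst), quinoline, hexane/EtOAc, rt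
Reagents that add atoms: none
Why: Lindlar semi-hydrogenation adds hydrogen syn on the poisoned palladium surface and should stop at the Z-alkene; the primary bromide and the arene are not affected.

Step 3
Reactants: 5 (Z)-16-bromo-1-phenylhexadec-4-ene; 6 N-methoxy-N-methylacetamide
Product: 8 (Z)-18-phenyloctadec-14-en-2-one, via [(Z)-16-phenylhexadec-12-en-1-yl]magnesium bromide 7 (not isolated)
Conditions: Mg, THF, 45 °C; then 6, THF, 0 °C; aq. NH4Cl
Reagents that add atoms: none
Why: Grignard formation and acyl substitution on a Weinreb-type amide; the chelated tetrahedral adduct should persist until work-up, so the methyl ketone is not attacked a second time.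

Step 4
Reactants: 8 (Z)-18-phenyloctadec-14-en-2-one
Product: 10 tert-butyldimethyl{[(Z)-18-phenyloctadeca-1,14-dien-2-yl]oxy}silane, via lithium (Z)-18-phenyloctadeca-1,14-dien-2-olate 9 (not isolated)
Conditions: lithium diisopropylamide, THF, −78 °C (ketone added to the base); then TBSCl, DMPU, −78 °C to rt
Reagents that add atoms: tert-butyldimethylsilyl chloride, CC(C)(C)[Si](C)(C)Cl
Why: Kinetic enolisation with a hindered lithium amide at −78 °C should remove a methyl proton rather than a methylene proton, and O-silylation of 9 gives the 2-silyloxy-1-alkene. This decides that the ring oxygen will sit on the chain-bearing carbon.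

Step 5
Reactants: 10 tert-butyldimethyl{[(Z)-18-phenyloctadeca-1,14-dien-2-yl]oxy}silane; 11 trichloroacetyl chloride
Product: 13 rac-3-[(tert-butyldimethylsilyl)oxy]-2,2-dichloro-3-[(Z)-16-phenylhexadec-12-en-1-yl]cyclobutan-1-one, via dichloroketene 12 (not isolated)
Conditions: 11 (1.3 equiv, slow addition), Zn(Cu), Et2O/DME, 0 °C to rt
Reagents that add atoms: none
Why: Dichloroketene [2+2] cycloaddition: the nucleophilic terminal carbon of the enol ether bonds to the central ketene carbon, so the silyloxy carbon ends up next to CCl2 and 1,3 to the carbonyl. The electron-rich enol ether should react much faster than the isolated chain alkene, and DME ties up ZnCl2. The stereocentre formed here is racemic, which is of no consequence because step 6 restores the mirror plane.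

Step 6
Reactants: 13 rac-3-[(tert-butyldimethylsilyl)oxy]-2,2-dichloro-3-[(Z)-16-phenylhexadec-12-en-1-yl]cyclobutan-1-one
Product: 14 3-[(tert-butyldimethylsilyl)oxy]-3-[(Z)-16-phenylhexadec-12-en-1-yl]cyclobutan-1-one
Conditions: Zn dust, AcOH, TMEDA, EtOH, 0 °C to rt
Reagents that add atoms: none
Why: Reductive dechlorination of an α,α-dichlorocyclobutanone by zinc through zinc enolates that are protonated at once in the buffered medium. The AcOH/TMEDA buffer avoids the free acid that would open the donor–acceptor four-membered ring, and loss of both chlorines makes the two α-methylenes equivalent, so 14 is achiral.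

Step 7
Reactants: 14 3-[(tert-butyldimethylsilyl)oxy]-3-[(Z)-16-phenylhexadec-12-en-1-yl]cyclobutan-1-one; 15 ethyne
Product: 16 (S)-5-[(tert-butyldimethylsilyl)oxy]-5-[(Z)-16-phenylhexadec-12-en-1-yl]cyclohex-2-en-1-one
Conditions: Ni(cod)2 (10 mol %), neomenthyldiphenylphosphine (20 mol %, enantiomer giving (S)-16), 15 (dilute toluene solution, slow feed), toluene, 50 °C
Reagents that add atoms: none
Why: Proposed new method: zerovalent nickel binds the carbonyl group of 14 and ethyne and couples them oxidatively to a spiro oxanickelacyclopentene (C1–C2 formed); β-carbon elimination, driven by release of four-membered-ring strain, then moves one α-methylene from C1 to nickel to give a seven-membered nickelacycle containing the ketone, and C(sp2)–C(sp3) reductive elimination forms C3–C4 and returns zerovalent nickel. The closest known reaction type is the nickel-catalysed insertion of internal alkynes into 3,3-disubstituted cyclobutanones to give cyclohexenones, with enantioselective intramolecular versions; untested here are ethyne as the alkyne, an oxygen substituent on the ring carbon opposite the carbonyl, and enantiocontrol between two separate partners. The six-membered ring is closed by reductive elimination from the seven-membered metallacycle, that is a ring contraction at nickel and overall a two-carbon enlargement of the four-membered ring, not a cycloaddition. C5 is the only new stereocentre and is under catalyst control: the chiral phosphine decides which of the two enantiotopic carbonyl–methylene bonds is cleaved, the cleaved methylene becoming C4 and the other C6. The selectivity needed is therefore enantiotopic-bond selection, and the substrate helps because the carbon adjacent to both candidate methylenes carries a bulky silyloxy group and a slim n-alkyl chain, a large steric contrast held rigidly in the puckered ring close to the metal. That carbon is fully substituted, so the alkylnickel intermediate has no β-hydrogen, loss of the β-silyloxy group should be slower than reductive elimination because silyloxide is a poor leaving group, and the symmetry of ethyne removes any regiochemical question. Ethyne is fed slowly to keep its concentration low and suppress nickel-catalysed oligomerisation and further reaction of 16, while the isolated Z-alkene and the arene bind zerovalent nickel too weakly to interfere. The sense of induction is to be established on the first run, and whichever enantiomer gives (S)-16 is used, either of this ligand or of another bulky electron-rich chiral monophosphine from the screen.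

Step 8
Reactants: 16 (S)-5-[(tert-butyldimethylsilyl)oxy]-5-[(Z)-16-phenylhexadec-12-en-1-yl]cyclohex-2-en-1-one
Product: 17 (1S,5S)-5-[(tert-butyldimethylsilyl)oxy]-5-[(Z)-16-phenylhexadec-12-en-1-yl]cyclohex-2-en-1-ol
Conditions: (R)-1-methyl-3,3-diphenyltetrahydro-1H,3H-pyrrolo[1,2-c][1,3,2]oxazaborole (0.3 equiv), catecholborane, toluene, −78 °C; then MeOH, aq. NaOH
Reagents that add atoms: none
Why: Corey–Bakshi–Shibata reduction with catecholborane, which reduces the enone 1,2 and should not hydroborate the chain alkene at −78 °C. With the alkenyl arm C2 as the large group and the C6 methylene as the small one, the (R)-catalyst should deliver hydride anti to the C5 oxygen and set C1 as (S), cis to the silyloxy group. Reagent control is used because the two C5 substituents give no dependable ring bias, and any (R)-16 carried over becomes a separable trans diastereomer.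

Step 9
Reactants: 17 (1S,5S)-5-[(tert-butyldimethylsilyl)oxy]-5-[(Z)-16-phenylhexadec-12-en-1-yl]cyclohex-2-en-1-ol
Product: 18 (1S,3S)-1-[(Z)-16-phenylhexadec-12-en-1-yl]cyclohex-4-ene-1,3-diol
Conditions: Bu4NF, THF, rt to 50 °C
Reagents that add atoms: none
Why: Fluoride cleavage of the hindered tertiary silyl ether, driven by the Si–F bond. No carbonyl is left in the ring, so there is no β-elimination pathway and both stereocentres stay as set.

## Compound list

1 | 5-phenylpent-1-yne | C#CCCCc1ccccc1 | starting material
2 | 1,11-dibromoundecane | BrCCCCCCCCCCCBr | starting material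
3 | lithium 5-phenylpent-1-yn-1-ide | [Li]C#CCCCc1ccccc1 | intermediate
4 | 16-bromo-1-phenylhexadec-4-yne | BrCCCCCCCCCCCC#CCCCc1ccccc1 | intermediate
5 | (Z)-16-bromo-1-phenylhexadec-4-ene | BrCCCCCCCCCCC/C=C\CCCc1ccccc1 | intermediate
6 | N-methoxy-N-methylacetamide | CC(=O)N(C)OC | starting material
7 | [(Z)-16-phenylhexadec-12-en-1-yl]magnesium bromide | Br[Mg]CCCCCCCCCCC/C=C\CCCc1ccccc1 | intermediate
8 | (Z)-18-phenyloctadec-14-en-2-one | CC(=O)CCCCCCCCCCC/C=C\CCCc1ccccc1 | intermediate
9 | lithium (Z)-18-phenyloctadeca-1,14-dien-2-olate | [Li]OC(=C)CCCCCCCCCCC/C=C\CCCc1ccccc1 | intermediate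
10 | tert-butyldimethyl{[(Z)-18-phenyloctadeca-1,14-dien-2-yl]oxy}silane | C=C(O[Si](C)(C)C(C)(C)C)CCCCCCCCCCC/C=C\CCCc1ccccc1 | intermediate
11 | trichloroacetyl chloride | ClC(=O)C(Cl)(Cl)Cl | starting material
12 | dichloroketene | O=C=C(Cl)Cl | intermediate
13 | rac-3-[(tert-butyldimethylsilyl)oxy]-2,2-dichloro-3-[(Z)-16-phenylhexadec-12-en-1-yl]cyclobutan-1-one (racemic) | O=C1CC(O[Si](C)(C)C(C)(C)C)(CCCCCCCCCCC/C=C\CCCc2ccccc2)C1(Cl)Cl | intermediate
14 | 3-[(tert-butyldimethylsilyl)oxy]-3-[(Z)-16-phenylhexadec-12-en-1-yl]cyclobutan-1-one (achiral) | O=C1CC(O[Si](C)(C)C(C)(C)C)(CCCCCCCCCCC/C=C\CCCc2ccccc2)C1 | intermediate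
15 | ethyne | C#C | starting material
16 | (S)-5-[(tert-butyldimethylsilyl)oxy]-5-[(Z)-16-phenylhexadec-12-en-1-yl]cyclohex-2-en-1-one | O=C1C=CC[C@@](O[Si](C)(C)C(C)(C)C)(CCCCCCCCCCC/C=C\CCCc2ccccc2)C1 | intermediate
17 | (1S,5S)-5-[(tert-butyldimethylsilyl)oxy]-5-[(Z)-16-phenylhexadec-12-en-1-yl]cyclohex-2-en-1-ol | O[C@@H]1C=CC[C@@](O[Si](C)(C)C(C)(C)C)(CCCCCCCCCCC/C=C\CCCc2ccccc2)C1 | intermediate
18 | (1S,3S)-1-[(Z)-16-phenylhexadec-12-en-1-yl]cyclohex-4-ene-1,3-diol | O[C@@H]1C=CC[C@@](O)(CCCCCCCCCCC/C=C\CCCc2ccccc2)C1 | target

## Step count and risk

Total: 9 steps. Longest linear sequence: 9 steps (from 1).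

Least certain steps:

Step 7 (key step). Ethyne may be consumed by nickel-catalysed cyclotrimerisation or oligomerisation faster than it couples with the ketone. The choice between the two enantiotopic ring bonds may also be poorly discriminated, because the differentiating carbon is two bonds away from nickel. Loss of the silyloxy group from the alkylnickel intermediate, followed by aromatisation, is a third possibility. The fallback uses known chemistry, leaves the route at Grignard reagent 7 and returns at 16.
- Addition of 7 to 3-ethoxycyclohex-2-en-1-one with acidic work-up (Stork–Danheiser transposition) should give 3-[(Z)-16-phenylhexadec-12-en-1-yl]cyclohex-2-en-1-one F1.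
- Asymmetric nucleophilic epoxidation catalysed by a cinchona primary-amine salt (9-amino-9-deoxy-epi-quinine or its quinidine-derived pseudoenantiomer as trifluoroacetate, aqueous H2O2, dioxane) should give (1S,6S)-6-[(Z)-16-phenylhexadec-12-en-1-yl]-7-oxabicyclo[4.1.0]heptan-2-one F2, which fixes the C5 oxygen.
- Reductive opening at the α-carbon ((PhSe)2, NaBH4, AcOH, EtOH) gives (S)-3-hydroxy-3-[(Z)-16-phenylhexadec-12-en-1-yl]cyclohexan-1-one F3.
- Silylation (TBSOTf, 2,6-lutidine) gives (S)-3-[(tert-butyldimethylsilyl)oxy]-3-[(Z)-16-phenylhexadec-12-en-1-yl]cyclohexan-1-one F4.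
- Kinetic enolisation away from the quaternary carbon (lithium diisopropylamide, Me3SiCl, −78 °C) gives (S)-tert-butyldimethyl({1-[(Z)-16-phenylhexadec-12-en-1-yl]-3-[(trimethylsilyl)oxy]cyclohex-3-en-1-yl}oxy)silane F5.
- Saegusa–Ito oxidation with Pd(OAc)2 in MeCN gives 16.

Step 6. The dichlorocyclobutanone carries a donor oxygen opposite an acceptor carbonyl, so ring opening by retro-aldol-type cleavage, or expulsion of silanolate from the zinc enolate, may compete with simple dechlorination. The fallback avoids the ketene adduct altogether, leaves the route at 7 and returns at 14.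
- Addition of 7 (with anhydrous CeCl3) to commercial 3-(benzyloxy)cyclobutan-1-one gives 3-(benzyloxy)-1-[(Z)-16-phenylhexadec-12-en-1-yl]cyclobutan-1-ol F6 as a cis/trans mixture.
- Silylation (TBSOTf, 2,6-lutidine) gives {[3-(benzyloxy)-1-[(Z)-16-phenylhexadec-12-en-1-yl]cyclobutyl]oxy}(tert-butyl)dimethylsilane F7.
- Reductive debenzylation with lithium 4,4'-di-tert-butylbiphenylide in THF at −78 °C, which spares the Z-alkene, gives 3-[(tert-butyldimethylsilyl)oxy]-3-[(Z)-16-phenylhexadec-12-en-1-yl]cyclobutan-1-ol F8.
- Dess–Martin oxidation gives 14, both diastereomers converging.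

Step 8. Facial selectivity may be poor if the intrinsic bias of the ring opposes the catalyst (mismatched pair), or if the C6 methylene, which is next to a quaternary carbon, is not read as the small group. The fallback replaces facial selection by inversion, leaves the route at 16 and returns at 17.
- Luche reduction (NaBH4, CeCl3·7H2O, MeOH, −78 °C) gives the allylic alcohol as a mixture of C1 epimers. The cis epimer is 17.
- The trans epimer (1R,5S)-5-[(tert-butyldimethylsilyl)oxy]-5-[(Z)-16-phenylhexadec-12-en-1-yl]cyclohex-2-en-1-ol F9 is separated and inverted under Mitsunobu conditions (4-nitrobenzoic acid, PPh3, DIAD) to (1S,5S)-5-[(tert-butyldimethylsilyl)oxy]-5-[(Z)-16-phenylhexadec-12-en-1-yl]cyclohex-2-en-1-yl 4-nitrobenzoate F10.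
- Methanolysis (K2CO3, MeOH) returns 17.

Step 4. Deprotonation may not be fully selective for the methyl group, or the enolate may equilibrate before silylation. Internal enol ether isomers would then be carried into 2-substituted cyclobutanones. The fallback makes the enol ether regiospecifically by olefination, leaves the route at 7 and returns at 10.
- Carboxylation of 7 with CO2 gives (Z)-17-phenylheptadec-13-enoic acid F11.
- Silylation (TBSCl, imidazole) gives tert-butyldimethylsilyl (Z)-17-phenylheptadec-13-enoate F12.
- Petasis methylenation (Cp2TiMe2, toluene, 70 °C) of the silyl ester gives 10 directly.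

## Further compounds

F1 | step 7 | 3-[(Z)-16-phenylhexadec-12-en-1-yl]cyclohex-2-en-1-one | O=C1C=C(CCCCCCCCCCC/C=C\CCCc2ccccc2)CCC1
F2 | step 7 | (1S,6S)-6-[(Z)-16-phenylhexadec-12-en-1-yl]-7-oxabicyclo[4.1.0]heptan-2-one | O=C1CCC[C@]2(CCCCCCCCCCC/C=C\CCCc3ccccc3)O[C@H]12
F3 | step 7 | (S)-3-hydroxy-3-[(Z)-16-phenylhexadec-12-en-1-yl]cyclohexan-1-one | O=C1CCC[C@@](O)(CCCCCCCCCCC/C=C\CCCc2ccccc2)C1
F4 | step 7 | (S)-3-[(tert-butyldimethylsilyl)oxy]-3-[(Z)-16-phenylhexadec-12-en-1-yl]cyclohexan-1-one | O=C1CCC[C@@](O[Si](C)(C)C(C)(C)C)(CCCCCCCCCCC/C=C\CCCc2ccccc2)C1
F5 | step 7 | (S)-tert-butyldimethyl({1-[(Z)-16-phenylhexadec-12-en-1-yl]-3-[(trimethylsilyl)oxy]cyclohex-3-en-1-yl}oxy)silane | C[Si](C)(C)OC1=CCC[C@@](O[Si](C)(C)C(C)(C)C)(CCCCCCCCCCC/C=C\CCCc2ccccc2)C1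
F6 | step 6 | 3-(benzyloxy)-1-[(Z)-16-phenylhexadec-12-en-1-yl]cyclobutan-1-ol (cis/trans mixture) | OC1(CCCCCCCCCCC/C=C\CCCc2ccccc2)CC(OCc3ccccc3)C1
F7 | step 6 | {[3-(benzyloxy)-1-[(Z)-16-phenylhexadec-12-en-1-yl]cyclobutyl]oxy}(tert-butyl)dimethylsilane (cis/trans mixture) | CC(C)(C)[Si](C)(C)OC1(CCCCCCCCCCC/C=C\CCCc2ccccc2)CC(OCc3ccccc3)C1
F8 | step 6 | 3-[(tert-butyldimethylsilyl)oxy]-3-[(Z)-16-phenylhexadec-12-en-1-yl]cyclobutan-1-ol (cis/trans mixture) | CC(C)(C)[Si](C)(C)OC1(CCCCCCCCCCC/C=C\CCCc2ccccc2)CC(O)C1
F9 | step 8 | (1R,5S)-5-[(tert-butyldimethylsilyl)oxy]-5-[(Z)-16-phenylhexadec-12-en-1-yl]cyclohex-2-en-1-ol | O[C@H]1C=CC[C@@](O[Si](C)(C)C(C)(C)C)(CCCCCCCCCCC/C=C\CCCc2ccccc2)C1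
F10 | step 8 | (1S,5S)-5-[(tert-butyldimethylsilyl)oxy]-5-[(Z)-16-phenylhexadec-12-en-1-yl]cyclohex-2-en-1-yl 4-nitrobenzoate | O=C(O[C@@H]1C=CC[C@@](O[Si](C)(C)C(C)(C)C)(CCCCCCCCCCC/C=C\CCCc2ccccc2)C1)c1ccc(cc1)[N+](=O)[O-]
F11 | step 4 | (Z)-17-phenylheptadec-13-enoic acid | OC(=O)CCCCCCCCCCC/C=C\CCCc1ccccc1
F12 | step 4 | tert-butyldimethylsilyl (Z)-17-phenylheptadec-13-enoate | CC(C)(C)[Si](C)(C)OC(=O)CCCCCCCCCCC/C=C\CCCc1ccccc1
A1 | alternative 1 | (5S,6S)-3,5-bis[(tert-butyldimethylsilyl)oxy]-6-ethenyloxan-2-one (configuration at C3 immaterial) | C=C[C@@H]1OC(=O)C(O[Si](C)(C)C(C)(C)C)C[C@@H]1O[Si](C)(C)C(C)(C)C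
A2 | alternative 1 | (1S,5S)-1,5-bis[(tert-butyldimethylsilyl)oxy]cyclohex-3-ene-1-carboxylic acid | CC(C)(C)[Si](C)(C)O[C@@H]1C=CC[C@@](O[Si](C)(C)C(C)(C)C)(C(=O)O)C1
A3 | alternative 2 | (R)-{2-[(Z)-16-phenylhexadec-12-en-1-yl]oxiran-2-yl}methyl 4-methylbenzenesulfonate | Cc1ccc(cc1)S(=O)(=O)OC[C@@]2(CCCCCCCCCCC/C=C\CCCc3ccccc3)CO2
A4 | alternative 2 | (R)-2-[(2-methyl-1,3-dithian-2-yl)methyl]-2-[(Z)-16-phenylhexadec-12-en-1-yl]oxirane | CC1(SCCCS1)C[C@]2(CCCCCCCCCCC/C=C\CCCc3ccccc3)CO2
A5 | alternative 3 | tert-butyl (S)-1-(16-phenylhexadec-12-yn-1-yl)cyclohex-3-en-1-yl carbonate | CC(C)(C)OC(=O)O[C@]1(CCCCCCCCCCCC#CCCCc2ccccc2)CC=CCC1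
A6 | alternative 3 | 8-iodo-5-(16-phenylhexadec-12-yn-1-yl)-2,4-dioxabicyclo[3.3.1]nonan-3-one (iodine anti to the carbonate bridge) | O=C1O[C@@H]2[C@@H](I)CC[C@](CCCCCCCCCCCC#CCCCc3ccccc3)(O1)C2
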